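**Plan**
1. The target is (8S)-1,13-bis[(2S)-2-methylbutanoyl]-8-[(2Z)-undec-2-en-1-yl]-1,5,9,13-tetraazacyclooctadecan-6-one (ring locants used below). Retrosynthetic cuts, in order: N9–C10 (sulfonamide N-alkylation), lactam N5–C6, exchange of N9 on C8 for a carboxyl (Curtius read backwards), then the bond from C8 to the allylic CH2 of the side chain.
2. Enabling feature: the ring segment N9–C8H–C7H2–C6(=O) is a β-amino amide. With N9 read as a former carboxyl, C8 is the α-carbon of a succinic half-ester, so its C–H is enolisable and can take the side chain by SN2 with a preformed (Z)-allylic bromide, which keeps both the CH2 terminus and the cis geometry.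
3. Forward, acid arm: dec-1-yne → (2Z)-1-bromoundec-2-ene; alkylation of the succinate imide of (4S)-4-benzyloxazolidin-2-one; auxiliary cleavage; Curtius; N-(2-nitrobenzenesulfonyl) (Ns) protection.
4. Forward, polyamine arm: 5-aminopentan-1-ol + acrylonitrile, N-acylation, mesylate displacement by 3-aminopropan-1-ol, second N-acylation, nitrile hydrogenation; both acylations use one isolated pentafluorophenyl ester of (2S)-2-methylbutanoic acid.
5. Union: amide coupling of the two arms, then the only ring (18-membered) is closed by intramolecular Mitsunobu alkylation of the Ns-amide at N9; thiolate removes Ns.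
6. Stereochemistry: C8 (S) comes from the auxiliary-controlled alkylation and is retained in the Curtius shift; the Z-alkene comes from Lindlar semihydrogenation of the propargylic alcohol; both acyl centres come from commercial (2S)-2-methylbutanoic acid.

Key step: step 5

**Route**

Step 1
Reactants: 1 dec-1-yne; 2 paraformaldehyde
Product: 4 undec-2-yn-1-ol, via lithium dec-1-yn-1-ide 3 (not isolated)
Conditions: n-BuLi, THF, −78 °C; (CH2O)n, −78 °C to rt; then H2O
Reagents that add atoms: none
Why: Deprotonation of the terminal alkyne and addition of the lithium acetylide to formaldehyde (acetylide hydroxymethylation) should give the propargylic alcohol.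

Step 2
Reactants: 4 undec-2-yn-1-ol
Product: 5 (2Z)-undec-2-en-1-ol
Conditions: H2 (1 bar), Pd/CaCO3 poisoned with Pb(OAc)2 (Lindlar catalyst), quinoline, EtOAc, rt
Reagents that add atoms: none
Why: Lindlar semihydrogenation adds H2 syn to the alkyne on the poisoned Pd surface, so the cis alkene should form while quinoline suppresses over-reduction.

Step 3
Reactants: 5 (2Z)-undec-2-en-1-ol
Product: 6 (2Z)-1-bromoundec-2-ene
Conditions: CBr4, PPh3, CH2Cl2, −20 to 0 °C
Reagents that add atoms: carbon tetrabromide, BrC(Br)(Br)Br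
Why: Appel reaction, in which bromide displaces the activated primary allylic oxygen by SN2 at low temperature, which should leave the Z double bond in place.

Step 4
Reactants: 7 4-tert-butoxy-4-oxobutanoic acid; 8 (4S)-4-benzyl-1,3-oxazolidin-2-one
Product: 10 tert-butyl 4-[(4S)-4-benzyl-2-oxo-1,3-oxazolidin-3-yl]-4-oxobutanoate, via mixed pivalic anhydride 9 (not isolated)
Conditions: pivaloyl chloride, Et3N, THF, −20 °C; then LiCl, 8, −20 °C to rt
Reagents that add atoms: none
Why: N-Acylation of the oxazolidinone through the mixed anhydride with LiCl/Et3N activation; the hindered pivaloyl carbonyl is not attacked, so only the succinyl group should be transferred.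

Step 5
Reactants: 10 tert-butyl 4-[(4S)-4-benzyl-2-oxo-1,3-oxazolidin-3-yl]-4-oxobutanoate; 6 (2Z)-1-bromoundec-2-ene
Product: 12 tert-butyl (3S,5Z)-3-{[(4S)-4-benzyl-2-oxo-1,3-oxazolidin-3-yl]carbonyl}tetradec-5-enoate, via sodium (Z)-enolate 11 (not isolated)
Conditions: NaN(SiMe3)2, THF, −78 °C; then 6, −78 to −45 °C; aq. NH4Cl
Reagents that add atoms: none
Why: NaN(SiMe3)2 removes a proton from the CH2 next to the imide carbonyl (more acidic than the CH2 next to the tert-butyl ester) to give the sodium-chelated (Z)-enolate 11, whose α-carbon displaces bromide from the primary allylic carbon of 6 by SN2. The closest known reaction type is the Evans asymmetric alkylation of N-acyloxazolidinones, succinate-derived imides included, with allylic halides. No ring is closed. The new stereocentre is controlled by the benzyl group at C4 of the oxazolidinone: in the rigid chelate it shields one enolate face, so the electrophile should enter anti to it and give the (3S) centre. The step needs attack at the CH2 terminus of the allyl unit (not at its far alkene carbon) and retention of the cis geometry; both should be secured because an uncatalysed SN2 at the unhindered CH2–Br carbon passes through no allyl-metal or allyl-cation species. Any minor diastereomer should be removable by chromatography at this stage.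

Step 6
Reactants: 12 tert-butyl (3S,5Z)-3-{[(4S)-4-benzyl-2-oxo-1,3-oxazolidin-3-yl]carbonyl}tetradec-5-enoate
Product: 14 (2S,4Z)-2-(2-tert-butoxy-2-oxoethyl)tridec-4-enoic acid, via peroxy acid 13 (not isolated)
Conditions: LiOH, H2O2, THF/H2O, 0 °C; then aq. Na2SO3; 1 M HCl to pH 3
Reagents that add atoms: hydrogen peroxide, OO
Why: Lithium hydroperoxide attacks the exocyclic imide carbonyl selectively (Evans auxiliary cleavage), the tert-butyl ester and alkene should stay untouched, and sulfite reduces peroxy acid 13 to the acid without epimerising the α-centre.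

Step 7
Reactants: 14 (2S,4Z)-2-(2-tert-butoxy-2-oxoethyl)tridec-4-enoic acid
Product: 17 (3S,5Z)-3-aminotetradec-5-enoic acid hydrochloride, via acyl azide 15 (not isolated), via isocyanate 16 (not isolated)
Conditions: diphenylphosphoryl azide, Et3N, toluene, rt then 85 °C; then 4 M aq. HCl/1,4-dioxane, 60 °C
Reagents that add atoms: diphenylphosphoryl azide, [N-]=[N+]=NP(=O)(Oc1ccccc1)Oc1ccccc1; hydrogen chloride, Cl
Why: Curtius rearrangement, in which acyl azide 15 loses N2 with a 1,2-shift of the stereogenic carbon to nitrogen with retention; hot aqueous HCl should then hydrolyse isocyanate 16 with decarboxylation and cleave the tert-butyl ester, the protonated amine being unable to add to remaining isocyanate.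

Step 8
Reactants: 17 (3S,5Z)-3-aminotetradec-5-enoic acid hydrochloride
Product: 18 (3S,5Z)-3-{[(2-nitrophenyl)sulfonyl]amino}tetradec-5-enoic acid
Conditions: 2-nitrobenzenesulfonyl chloride, Na2CO3, THF/H2O, 0 °C to rt; then 1 M HCl
Reagents that add atoms: 2-nitrobenzenesulfonyl chloride, O=S(=O)(Cl)c1ccccc1[N+](=O)[O-]
Why: Schotten–Baumann sulfonylation of the amine installs the Ns group, which makes the N–H acidic enough for the later Mitsunobu alkylation.

Step 9
Reactants: 19 5-aminopentan-1-ol; 20 acrylonitrile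
Product: 21 3-[(5-hydroxypentyl)amino]propanenitrile
Conditions: MeOH, 0 °C to rt
Reagents that add atoms: none
Why: Aza-Michael addition (cyanoethylation) of the primary amine should stop at the mono-adduct with one equivalent at room temperature, and the alcohol does not add without base.

Step 10
Reactants: 22 (2S)-2-methylbutanoic acid
Product: 23 pentafluorophenyl (2S)-2-methylbutanoate
Conditions: C6F5OH, N,N'-dicyclohexylcarbodiimide, EtOAc, 0 °C to rt; filtration of the urea, short silica plug
Reagents that add atoms: pentafluorophenol, Oc1c(F)c(F)c(F)c(F)c1F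
Why: Carbodiimide-mediated esterification of the acid with the acidic phenol should give an isolable active ester that serves both N-acylations, and a simple α-alkyl acid has no oxazolone pathway, so the (S) centre should be kept.

Step 11
Reactants: 21 3-[(5-hydroxypentyl)amino]propanenitrile; 23 pentafluorophenyl (2S)-2-methylbutanoate
Product: 24 (2S)-N-(2-cyanoethyl)-N-(5-hydroxypentyl)-2-methylbutanamide
Conditions: iPr2NEt, CH2Cl2, rt
Reagents that add atoms: none
Why: Aminolysis of the pentafluorophenyl active ester by the secondary amine should be much faster than acylation of the primary alcohol, which would need an acyl-transfer catalyst, and the mild base should not epimerise the α-centre.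

Step 12
Reactants: 24 (2S)-N-(2-cyanoethyl)-N-(5-hydroxypentyl)-2-methylbutanamide
Product: 25 5-{(2-cyanoethyl)[(2S)-2-methylbutanoyl]amino}pentyl methanesulfonate
Conditions: methanesulfonyl chloride, Et3N, CH2Cl2, 0 °C
Reagents that add atoms: methanesulfonyl chloride, CS(=O)(=O)Cl
Why: Sulfonylation turns the primary alcohol into a leaving group while the tertiary amide and nitrile are inert.

Step 13
Reactants: 25 5-{(2-cyanoethyl)[(2S)-2-methylbutanoyl]amino}pentyl methanesulfonate; 26 3-aminopropan-1-ol
Product: 27 (2S)-N-(2-cyanoethyl)-N-{5-[(3-hydroxypropyl)amino]pentyl}-2-methylbutanamide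
Conditions: 26 in large excess, MeCN, 60 °C
Reagents that add atoms: none
Why: SN2 amination of the primary mesylate; the excess of amino alcohol should make monoalkylation dominant, and nitrogen is far more nucleophilic than the hydroxyl.

Step 14
Reactants: 27 (2S)-N-(2-cyanoethyl)-N-{5-[(3-hydroxypropyl)amino]pentyl}-2-methylbutanamide; 23 pentafluorophenyl (2S)-2-methylbutanoate
Product: 28 (2S)-N-(2-cyanoethyl)-N-(5-{(3-hydroxypropyl)[(2S)-2-methylbutanoyl]amino}pentyl)-2-methylbutanamide
Conditions: iPr2NEt, CH2Cl2, rt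
Reagents that add atoms: none
Why: The same N-selective aminolysis of the pentafluorophenyl active ester should acylate the new secondary amine in the presence of the free alcohol.

Step 15
Reactants: 28 (2S)-N-(2-cyanoethyl)-N-(5-{(3-hydroxypropyl)[(2S)-2-methylbutanoyl]amino}pentyl)-2-methylbutanamide
Product: 29 (2S)-N-(3-aminopropyl)-N-(5-{(3-hydroxypropyl)[(2S)-2-methylbutanoyl]amino}pentyl)-2-methylbutanamide
Conditions: H2 (4 bar), Raney Ni, NH3 in MeOH, rt
Reagents that add atoms: none
Why: Catalytic hydrogenation of the nitrile to the primary amine; ammonia suppresses secondary-amine formation, the amides and alcohol are not reduced, and no alkene is present in this arm.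

Step 16
Reactants: 18 (3S,5Z)-3-{[(2-nitrophenyl)sulfonyl]amino}tetradec-5-enoic acid; 29 (2S)-N-(3-aminopropyl)-N-(5-{(3-hydroxypropyl)[(2S)-2-methylbutanoyl]amino}pentyl)-2-methylbutanamide
Product: 31 (3S,5Z)-N-[3-({5-[(3-hydroxypropyl)((2S)-2-methylbutanoyl)amino]pentyl}[(2S)-2-methylbutanoyl]amino)propyl]-3-{[(2-nitrophenyl)sulfonyl]amino}tetradec-5-enamide, via benzotriazolyl ester 30 (not isolated)
Conditions: EDC·HCl, HOBt, iPr2NEt, CH2Cl2/DMF, 0 °C to rt
Reagents that add atoms: none
Why: Aminolysis of active ester 30 by the primary amine (carbodiimide/HOBt amide coupling) should give the secondary amide, since the alcohol and the Ns–NH are much weaker nucleophiles.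

Step 17
Reactants: 31 (3S,5Z)-N-[3-({5-[(3-hydroxypropyl)((2S)-2-methylbutanoyl)amino]pentyl}[(2S)-2-methylbutanoyl]amino)propyl]-3-{[(2-nitrophenyl)sulfonyl]amino}tetradec-5-enamide
Product: 32 (8S)-1,13-bis[(2S)-2-methylbutanoyl]-9-[(2-nitrophenyl)sulfonyl]-8-[(2Z)-undec-2-en-1-yl]-1,5,9,13-tetraazacyclooctadecan-6-one
Conditions: PPh3, diethyl azodicarboxylate (slow addition), toluene/THF, high dilution (about 2 mM), rt
Reagents that add atoms: none
Why: Intramolecular Fukuyama–Mitsunobu reaction, in which only the Ns–NH (pKa about 10) is acidic enough to be alkylated by the activated primary alcohol, and high dilution should favour closure of the 18-membered ring over oligomerisation.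

Step 18
Reactants: 32 (8S)-1,13-bis[(2S)-2-methylbutanoyl]-9-[(2-nitrophenyl)sulfonyl]-8-[(2Z)-undec-2-en-1-yl]-1,5,9,13-tetraazacyclooctadecan-6-one
Product: 33 (8S)-1,13-bis[(2S)-2-methylbutanoyl]-8-[(2Z)-undec-2-en-1-yl]-1,5,9,13-tetraazacyclooctadecan-6-one
Conditions: PhSH, K2CO3, DMF, rt, under argon in the dark
Reagents that add atoms: none
Why: Fukuyama Ns cleavage, in which thiolate attacks the electron-poor nitroarene by SNAr and releases SO2 and the secondary amine; the amides should be untouched, and exclusion of air and light guards the Z-alkene against thiyl-radical isomerisation.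

**Compound list**
1 | dec-1-yne | CCCCCCCCC#C | starting material
2 | paraformaldehyde (used as formaldehyde) | C=O | starting material
3 | lithium dec-1-yn-1-ide | CCCCCCCCC#C[Li] | intermediate
4 | undec-2-yn-1-ol | CCCCCCCCC#CCO | intermediate
5 | (2Z)-undec-2-en-1-ol | CCCCCCCC/C=C\CO | intermediate
6 | (2Z)-1-bromoundec-2-ene | CCCCCCCC/C=C\CBr | intermediate
7 | 4-tert-butoxy-4-oxobutanoic acid (mono-tert-butyl succinate) | CC(C)(C)OC(=O)CCC(=O)O | starting material
8 | (4S)-4-benzyl-1,3-oxazolidin-2-one | O=C1N[C@@H](Cc2ccccc2)CO1 | starting material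
9 | mixed anhydride of 7 with pivalic acid | CC(C)(C)OC(=O)CCC(=O)OC(=O)C(C)(C)C | intermediate
10 | tert-butyl 4-[(4S)-4-benzyl-2-oxo-1,3-oxazolidin-3-yl]-4-oxobutanoate | CC(C)(C)OC(=O)CCC(=O)N1C(=O)OC[C@@H]1Cc1ccccc1 | intermediate
11 | sodium (Z)-enolate of 10 (enolate at the imide acyl group, O and CH2CO2tBu cis) | CC(C)(C)OC(=O)C/C=C(\[O-])N1C(=O)OC[C@@H]1Cc1ccccc1.[Na+] | intermediate
12 | tert-butyl (3S,5Z)-3-{[(4S)-4-benzyl-2-oxo-1,3-oxazolidin-3-yl]carbonyl}tetradec-5-enoate | CCCCCCCC/C=C\C[C@H](C(=O)N1C(=O)OC[C@@H]1Cc1ccccc1)CC(=O)OC(C)(C)C | intermediate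
13 | (2S,4Z)-2-(2-tert-butoxy-2-oxoethyl)tridec-4-eneperoxoic acid | CCCCCCCC/C=C\C[C@H](C(=O)OO)CC(=O)OC(C)(C)C | intermediate
14 | (2S,4Z)-2-(2-tert-butoxy-2-oxoethyl)tridec-4-enoic acid | CCCCCCCC/C=C\C[C@H](C(=O)O)CC(=O)OC(C)(C)C | intermediate
15 | (2S,4Z)-2-(2-tert-butoxy-2-oxoethyl)tridec-4-enoyl azide | CCCCCCCC/C=C\C[C@H](C(=O)N=[N+]=[N-])CC(=O)OC(C)(C)C | intermediate
16 | tert-butyl (3S,5Z)-3-isocyanatotetradec-5-enoate | CCCCCCCC/C=C\C[C@H](N=C=O)CC(=O)OC(C)(C)C | intermediate
17 | (3S,5Z)-3-aminotetradec-5-enoic acid hydrochloride | CCCCCCCC/C=C\C[C@H](N)CC(=O)O.Cl | intermediate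
18 | (3S,5Z)-3-{[(2-nitrophenyl)sulfonyl]amino}tetradec-5-enoic acid | CCCCCCCC/C=C\C[C@H](NS(=O)(=O)c1ccccc1[N+](=O)[O-])CC(=O)O | intermediate
19 | 5-aminopentan-1-ol | NCCCCCO | starting material
20 | acrylonitrile | C=CC#N | starting material
21 | 3-[(5-hydroxypentyl)amino]propanenitrile | N#CCCNCCCCCO | intermediate
22 | (2S)-2-methylbutanoic acid | CC[C@H](C)C(=O)O | starting material
23 | pentafluorophenyl (2S)-2-methylbutanoate | CC[C@H](C)C(=O)Oc1c(F)c(F)c(F)c(F)c1F | intermediate
24 | (2S)-N-(2-cyanoethyl)-N-(5-hydroxypentyl)-2-methylbutanamide | CC[C@H](C)C(=O)N(CCC#N)CCCCCO | intermediate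
25 | 5-{(2-cyanoethyl)[(2S)-2-methylbutanoyl]amino}pentyl methanesulfonate | CC[C@H](C)C(=O)N(CCC#N)CCCCCOS(C)(=O)=O | intermediate
26 | 3-aminopropan-1-ol | NCCCO | starting material
27 | (2S)-N-(2-cyanoethyl)-N-{5-[(3-hydroxypropyl)amino]pentyl}-2-methylbutanamide | CC[C@H](C)C(=O)N(CCC#N)CCCCCNCCCO | intermediate
28 | (2S)-N-(2-cyanoethyl)-N-(5-{(3-hydroxypropyl)[(2S)-2-methylbutanoyl]amino}pentyl)-2-methylbutanamide | CC[C@H](C)C(=O)N(CCC#N)CCCCCN(CCCO)C(=O)[C@@H](C)CC | intermediate
29 | (2S)-N-(3-aminopropyl)-N-(5-{(3-hydroxypropyl)[(2S)-2-methylbutanoyl]amino}pentyl)-2-methylbutanamide | CC[C@H](C)C(=O)N(CCCN)CCCCCN(CCCO)C(=O)[C@@H](C)CC | intermediate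
30 | 1H-benzotriazol-1-yl (3S,5Z)-3-{[(2-nitrophenyl)sulfonyl]amino}tetradec-5-enoate | CCCCCCCC/C=C\C[C@H](NS(=O)(=O)c1ccccc1[N+](=O)[O-])CC(=O)On1nnc2ccccc21 | intermediate
31 | (3S,5Z)-N-[3-({5-[(3-hydroxypropyl)((2S)-2-methylbutanoyl)amino]pentyl}[(2S)-2-methylbutanoyl]amino)propyl]-3-{[(2-nitrophenyl)sulfonyl]amino}tetradec-5-enamide | CCCCCCCC/C=C\C[C@H](NS(=O)(=O)c1ccccc1[N+](=O)[O-])CC(=O)NCCCN(C(=O)[C@@H](C)CC)CCCCCN(CCCO)C(=O)[C@@H](C)CC | intermediate
32 | (8S)-1,13-bis[(2S)-2-methylbutanoyl]-9-[(2-nitrophenyl)sulfonyl]-8-[(2Z)-undec-2-en-1-yl]-1,5,9,13-tetraazacyclooctadecan-6-one | CCCCCCCC/C=C\C[C@H]1CC(=O)NCCCN(C(=O)[C@@H](C)CC)CCCCCN(C(=O)[C@@H](C)CC)CCCN1S(=O)(=O)c1ccccc1[N+](=O)[O-] | intermediate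
33 | (8S)-1,13-bis[(2S)-2-methylbutanoyl]-8-[(2Z)-undec-2-en-1-yl]-1,5,9,13-tetraazacyclooctadecan-6-one | CCCCCCCC/C=C\C[C@H]1CC(=O)NCCCN(C(=O)[C@@H](C)CC)CCCCCN(C(=O)[C@@H](C)CC)CCCN1 | target

**Count**
Total steps: 18. Longest linear sequence: 10 steps (1, 2, 3, 5, 6, 7, 8, 16, 17, 18).

**Steps most likely to fail**

Step 17 (macrocyclisation). Intermolecular N-alkylation could outpace closure of the 18-membered ring and give oligomers. The activated primary alcohol could also be diverted by participation of the neighbouring tertiary amide oxygen. The fallback avoids alcohol activation and closes the ring at the lactam instead. It sets out from 14 and 29 and comes back at 33. Curtius rearrangement of 14 (diphenylphosphoryl azide, Et3N, toluene, 85 °C) through 15 and 16, with cold aqueous LiOH in THF in place of hot acid, would give tert-butyl (3S,5Z)-3-aminotetradec-5-enoate F1. Separately, Boc2O would convert 29 into tert-butyl N-[3-({5-[(3-hydroxypropyl)((2S)-2-methylbutanoyl)amino]pentyl}[(2S)-2-methylbutanoyl]amino)propyl]carbamate F2, and Dess–Martin periodinane would oxidise its alcohol to tert-butyl N-[3-({5-[((2S)-2-methylbutanoyl)(3-oxopropyl)amino]pentyl}[(2S)-2-methylbutanoyl]amino)propyl]carbamate F3. Reductive amination of F3 with F1 (NaBH(OAc)3, AcOH, 1,2-dichloroethane) would give the open-chain secondary amine tert-butyl (3S,5Z)-3-{[3-({5-[(3-{[(tert-butoxy)carbonyl]amino}propyl)((2S)-2-methylbutanoyl)amino]pentyl}[(2S)-2-methylbutanoyl]amino)propyl]amino}tetradec-5-enoate F4. CF3CO2H would remove the tert-butyl ester and the Boc group to give (3S,5Z)-3-{[3-({5-[(3-aminopropyl)((2S)-2-methylbutanoyl)amino]pentyl}[(2S)-2-methylbutanoyl]amino)propyl]amino}tetradec-5-enoic acid F5. Macrolactamisation of F5 at high dilution (pentafluorophenyl diphenylphosphinate, iPr2NEt, MeCN) should acylate the primary amine, since the hindered secondary amine could only form a four-membered lactam, and give 33 directly.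

Step 5 (key alkylation). The allylic bromide could lose its cis geometry by ionisation or bromide-induced allylic scrambling before it is consumed. The sodium enolate could also decompose during a slow alkylation, which would erode conversion and diastereomeric purity. The fallback is a catalyst-controlled glycine alkylation followed by one-carbon homologation. It sets out from 6 and comes back at 17. Phase-transfer alkylation of commercial tert-butyl N-(diphenylmethylidene)glycinate with 6 (O-allyl-N-(9-anthracenylmethyl)cinchonidinium bromide, CsOH·H2O, CH2Cl2, −60 °C) would give tert-butyl (2S,4Z)-2-[(diphenylmethylidene)amino]tridec-4-enoate F6. Aqueous HCl in dioxane would cleave imine and ester to (2S,4Z)-2-aminotridec-4-enoic acid hydrochloride F7. Boc2O/NaOH would give (2S,4Z)-2-[(tert-butoxycarbonyl)amino]tridec-4-enoic acid F8. Isobutyl chloroformate/N-methylmorpholine and then diazomethane would give tert-butyl N-[(3S,5Z)-1-diazo-2-oxotetradec-5-en-3-yl]carbamate F9. Wolff rearrangement (PhCO2Ag, Et3N, THF/H2O; Arndt–Eistert homologation with retention at the migrating carbon) would give (3S,5Z)-3-[(tert-butoxycarbonyl)amino]tetradec-5-enoic acid F10. HCl in dioxane would then return to 17.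

Step 7 (one-pot Curtius and hydrolysis). The isocyanate could be intercepted by amine that has already been liberated, giving the symmetrical urea. The hot aqueous acid could also cleave the ester incompletely and leave a zwitterionic mixture that is hard to purify. The fallback is capture and release through an isolable carbamate. It sets out from 14 and comes back at 17. The Curtius rearrangement would be run in tert-butanol (diphenylphosphoryl azide, Et3N, t-BuOH, reflux), so that isocyanate 16 formed from 15 is trapped as tert-butyl (3S,5Z)-3-[(tert-butoxycarbonyl)amino]tetradec-5-enoate F11, which can be chromatographed. Anhydrous HCl in dioxane at room temperature would then remove both tert-butyl groups and give 17.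

**Further compounds**
F1 | step 17 | tert-butyl (3S,5Z)-3-aminotetradec-5-enoate | CCCCCCCC/C=C\C[C@H](N)CC(=O)OC(C)(C)C
F2 | step 17 | tert-butyl N-[3-({5-[(3-hydroxypropyl)((2S)-2-methylbutanoyl)amino]pentyl}[(2S)-2-methylbutanoyl]amino)propyl]carbamate | CC[C@H](C)C(=O)N(CCCNC(=O)OC(C)(C)C)CCCCCN(CCCO)C(=O)[C@@H](C)CC
F3 | step 17 | tert-butyl N-[3-({5-[((2S)-2-methylbutanoyl)(3-oxopropyl)amino]pentyl}[(2S)-2-methylbutanoyl]amino)propyl]carbamate | CC[C@H](C)C(=O)N(CCCNC(=O)OC(C)(C)C)CCCCCN(CCC=O)C(=O)[C@@H](C)CC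
F4 | step 17 | tert-butyl (3S,5Z)-3-{[3-({5-[(3-{[(tert-butoxy)carbonyl]amino}propyl)((2S)-2-methylbutanoyl)amino]pentyl}[(2S)-2-methylbutanoyl]amino)propyl]amino}tetradec-5-enoate | CCCCCCCC/C=C\C[C@H](NCCCN(C(=O)[C@@H](C)CC)CCCCCN(CCCNC(=O)OC(C)(C)C)C(=O)[C@@H](C)CC)CC(=O)OC(C)(C)C
F5 | step 17 | (3S,5Z)-3-{[3-({5-[(3-aminopropyl)((2S)-2-methylbutanoyl)amino]pentyl}[(2S)-2-methylbutanoyl]amino)propyl]amino}tetradec-5-enoic acid | CCCCCCCC/C=C\C[C@H](NCCCN(C(=O)[C@@H](C)CC)CCCCCN(CCCN)C(=O)[C@@H](C)CC)CC(=O)O
F6 | step 5 | tert-butyl (2S,4Z)-2-[(diphenylmethylidene)amino]tridec-4-enoate | CCCCCCCC/C=C\C[C@H](N=C(c1ccccc1)c1ccccc1)C(=O)OC(C)(C)C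
F7 | step 5 | (2S,4Z)-2-aminotridec-4-enoic acid hydrochloride | CCCCCCCC/C=C\C[C@H](N)C(=O)O.Cl
F8 | step 5 | (2S,4Z)-2-[(tert-butoxycarbonyl)amino]tridec-4-enoic acid | CCCCCCCC/C=C\C[C@H](NC(=O)OC(C)(C)C)C(=O)O
F9 | step 5 | tert-butyl N-[(3S,5Z)-1-diazo-2-oxotetradec-5-en-3-yl]carbamate | CCCCCCCC/C=C\C[C@H](NC(=O)OC(C)(C)C)C(=O)C=[N+]=[N-]
F10 | step 5 | (3S,5Z)-3-[(tert-butoxycarbonyl)amino]tetradec-5-enoic acid | CCCCCCCC/C=C\C[C@H](NC(=O)OC(C)(C)C)CC(=O)O
F11 | step 7 | tert-butyl (3S,5Z)-3-[(tert-butoxycarbonyl)amino]tetradec-5-enoate | CCCCCCCC/C=C\C[C@H](NC(=O)OC(C)(C)C)CC(=O)OC(C)(C)C
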